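## Retrosynthetic overview

1. Feature: in ring B the oxygen-bearing C8 sits next to C7, and C7 carries the three-carbon unit C11–C13. A C8 alcohol beside a C7 isopropenyl group is the signature of a carbonyl-ene reaction. Ring B is therefore opened at C7–C8 to a C8 aldehyde (arm on C10) and a prenyl group (arm on C5) on a ring A ketone.
2. End game in reverse: the enone comes from oxidation at C8 and a shift of C11=C12 to C7=C11. The acetate and angelate come from the 3β,4β-diol. The C4 carbinol comes from MeMgBr on the C4 ketone, attacking the α face away from the C10 methyl. The C3 oxygen comes from a trivalent-iodine hydroxylation that ends on the β (equatorial) side.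
3. Precursor: C5–C6 is made by prenylation of the regiodefined C4=C5 enolate. C10 is made by copper-catalysed asymmetric AlMe3 addition to a 3-(2-silyloxyethyl)cyclohexenone, which is obtained by Birch reduction of 2-(3-methoxyphenyl)ethanol.
4. Ring order: ring A comes from the arene (step 1), and ring B is closed second (step 7).

Key step: step 7

Numbering remark: the eudesmane numbering of the target is used throughout. Ring A is C1–C5 and C10; ring B is C5–C10. β is the face of the C10 methyl. The target is 3β-OAng, 4β-OAc, 4α-Me, 5α-H, 10β-Me, which is (3S,4R,5R,10R).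

Assumption: L* is the phosphoramidite from 2,2'-biphenol and bis[(S)-1-(naphthalen-2-yl)ethyl]amine, taken to deliver methyl to the enone face that makes C10 R. If the sense of induction is the opposite, the (R,R)-amine ligand is used and nothing else changes.

## Route

Step 1
Reactants: 1 2-(3-methoxyphenyl)ethanol
Product: 3 3-(2-hydroxyethyl)cyclohex-2-en-1-one, via methoxy diene 2 (not isolated)
Conditions: Li, NH3 (l), t-BuOH, THF, −78 °C; then 2 M HCl, THF, rt
Reagents that add atoms: water, O
Why: Birch reduction leaves the two remaining alkenes on the carbons bearing the methoxy and alkyl donors, and aqueous acid then hydrolyses the enol ether and moves the β,γ-alkene into conjugation, which should give the 3-substituted enone without any stereocentre.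

Step 2
Reactants: 3 3-(2-hydroxyethyl)cyclohex-2-en-1-one
Product: 4 3-[2-(tert-butyldimethylsilyloxy)ethyl]cyclohex-2-en-1-one
Conditions: TBSCl, imidazole, CH2Cl2, 0 °C → rt
Reagents that add atoms: tert-butyldimethylsilyl chloride, CC(C)(C)[Si](C)(C)Cl
Why: Standard silyl ether formation at the only hydroxyl, so that the oxygen does not consume AlMe3 and survives the organometallic steps.

Step 3
Reactants: 4 3-[2-(tert-butyldimethylsilyloxy)ethyl]cyclohex-2-en-1-one; 5 trimethylaluminium
Product: 7 [(3R)-3-[2-(tert-butyldimethylsilyloxy)ethyl]-3-methylcyclohex-1-en-1-yl]oxytrimethylsilane, via dimethylaluminium enolate 6 (not isolated)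
Conditions: AlMe3 (1.5 equiv), Cu(O2CC4H3S) (copper thiophene-2-carboxylate, 2 mol %), L* (4 mol %), Et2O, −30 °C; then TMSOTf (2 equiv), THF, −30 → 0 °C
Reagents that add atoms: trimethylaluminium, C[Al](C)C; trimethylsilyl triflate, C[Si](C)(C)OS(=O)(=O)C(F)(F)F
Why: Copper-catalysed asymmetric conjugate addition of AlMe3 to a β-substituted cyclohexenone, in which the Lewis acidic aluminium activates the hindered enone, the monovalent copper–phosphoramidite complex selects the enone face and so sets the quaternary C10 as R, and O-silylation of the aluminium enolate fixes the C4=C5 enolate regiochemistry.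

Step 4
Reactants: 7 the (R)-trimethylsilyl enol ether; 8 prenyl bromide (1-bromo-3-methylbut-2-ene)
Product: 10 (2R,3R)-3-[2-(tert-butyldimethylsilyloxy)ethyl]-3-methyl-2-(3-methylbut-2-en-1-yl)cyclohexan-1-one (C5/C10 arms trans), via lithium enolate 9 (not isolated)
Conditions: MeLi (1.05 equiv), THF, 0 °C; then DMPU, prenyl bromide (3 equiv), −78 → −20 °C
Reagents that add atoms: prenyl bromide, CC(C)=CCBr
Why: MeLi cleaves the O–Si bond to release the regiodefined lithium enolate, which the reactive allylic bromide C-alkylates before proton transfer can scramble it (regiospecific enolate alkylation); the bromide should approach C5 anti to the bulkier silyloxyethyl arm on the adjacent quaternary C10, which sets the two arms trans, and the minor C5 epimer is removed by chromatography.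

Step 5
Reactants: 10 the prenylated silyloxy ketone
Product: 11 (2R,3R)-3-(2-hydroxyethyl)-3-methyl-2-(3-methylbut-2-en-1-yl)cyclohexan-1-one
Conditions: HF·pyridine, pyridine, THF, 0 °C → rt
Reagents that add atoms: none
Why: Fluoride-driven cleavage of the primary silyl ether in a weakly acidic buffered medium, which should not enolise the ketone and therefore leaves C5 untouched.

Step 6
Reactants: 11 the hydroxy ketone
Product: 12 2-[(1R,2R)-1-methyl-2-(3-methylbut-2-en-1-yl)-3-oxocyclohexyl]acetaldehyde (arms trans)
Conditions: Dess–Martin periodinane, CH2Cl2, 0 °C → rt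
Reagents that add atoms: none
Why: Dess–Martin oxidation takes the primary alcohol to the aldehyde under near-neutral conditions that spare the prenyl alkene, do not epimerise C5 and do not trigger aldol chemistry of the keto aldehyde.

Step 7
Reactants: 12 the trans keto aldehyde
Product: 13 (4aR,6S,7R,8aR)-6-hydroxy-4a-methyl-7-(prop-1-en-2-yl)octahydronaphthalen-1(2H)-one, which is 8α-hydroxy-7β-isopropenyl-10β-methyl-5αH-trans-decalin-4-one in target numbering
Conditions: Me2AlCl (2.5 equiv), CH2Cl2, −78 → −40 °C
Reagents that add atoms: none
Why: Me2AlCl binds the aldehyde oxygen, C7 of the prenyl alkene attacks C8 while a hydrogen of a C11 methyl passes to that oxygen in a six-centre array, and the alcohol–aluminium complex then loses methane, which removes the proton and makes the closure irreversible. The closest known reaction is the type 1 intramolecular carbonyl-ene cyclisation of δ,ε-unsaturated aldehydes (citronellal to isopulegol), whose six-atom chain is reproduced here with C10 and C5 of ring A as its two middle carbons. Ring B closes as a six-membered chair, exo with respect to both the C8=O and the C7=C11 π bonds, on the two equatorial arms of the ring A chair, so the trans C5/C10 relationship of 12 becomes the trans ring fusion and the gem-disubstituted C10 favours the folded chain. At C8 the aluminium-bound oxygen takes the equatorial α position because the axial β position is syn-axial to the C10 methyl, and at C7 the developing isopropenyl group takes the equatorial β position, trans to the oxygen, as the chair ene array demands. The step needs aldehyde over ketone and ene over aldol selectivity: the C4 ketone could reach the alkene only through a four- or five-membered ring and merely ties up one equivalent of Lewis acid (hence more than two equivalents), while the low temperature and the non-basic, proton-scavenging reagent hold back attack of C3 on C8 and enolisation at C5. Both new centres are removed again in steps 15 and 16, so only the C7–C8 bond and the C8/C11 functional pattern have to be delivered.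

Step 8
Reactants: 13 the hydroxy decalone
Product: 14 8α-(tert-butyldimethylsilyloxy)-7β-isopropenyl-10β-methyl-5αH-trans-decalin-4-one
Conditions: TBSCl, imidazole, DMF, rt → 40 °C
Reagents that add atoms: tert-butyldimethylsilyl chloride, CC(C)(C)[Si](C)(C)Cl
Why: Silyl ether formation at the equatorial C8 hydroxyl keeps ring B at the alcohol oxidation level, so that the C4 ketone is the only carbonyl present during the ring A chemistry.

Step 9
Reactants: 14 the silyloxy decalone
Product: 15 3β-hydroxy-4,4-dimethoxy-8α-(tert-butyldimethylsilyloxy)-7β-isopropenyl-10β-methyl-5αH-trans-decalin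
Conditions: PhI(OAc)2 (1.2 equiv), KOH (4 equiv), MeOH, 0 °C → rt
Reagents that add atoms: methanol, CO
Why: α-Hydroxylation with trivalent iodine in methanolic KOH (α-hydroxy dimethyl acetal formation), in which the less hindered C3 enolate is captured by iodine in the axial α position, methoxide adds to C4 from the α face to give the axial β alkoxide, this alkoxide expels iodobenzene from the rear in the required trans-diaxial arrangement, and methanolysis of the methoxy epoxide leaves the oxygen on C3 on the β (equatorial) side, the opposite of what direct enolate oxygenation would give.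

Step 10
Reactants: 15 the hydroxy dimethyl acetal
Product: 16 3β-hydroxy-8α-(tert-butyldimethylsilyloxy)-7β-isopropenyl-10β-methyl-5αH-trans-decalin-4-one
Conditions: p-TsOH·H2O (cat.), acetone/H2O, rt
Reagents that add atoms: water, O
Why: Acid-catalysed acetal hydrolysis is helped by release of the syn-axial strain between the 4β-methoxy group and the C10 methyl, so catalytic acid should suffice and spare the secondary silyl ether, and the equatorial hydrogen-bonded 3β-ketol is the more stable C3 epimer, so C3 and the trans-fused C5 are not at risk.

Step 11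
Reactants: 16 the 3β-hydroxy ketone; 17 methylmagnesium bromide
Product: 18 8α-(tert-butyldimethylsilyloxy)eudesm-11-ene-3β,4β-diol (4α-methyl, 5αH, 7β-isopropenyl)
Conditions: MeMgBr (4 equiv), THF, −78 → 0 °C
Reagents that add atoms: methylmagnesium bromide, C[Mg]Br
Why: Grignard 1,2-addition in which the first equivalent forms the C3 magnesium alkoxide, which chelates and activates the C4 carbonyl and discourages enolisation, while the axial C10 methyl blocks the β face, so methyl should enter from the α face (equatorial attack) and set C4 with 4α-methyl and 4β-hydroxyl, cis to the 3β-oxygen.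

Step 12
Reactants: 18 the 3β,4β-diol; 19 angelic acid ((Z)-2-methylbut-2-enoic acid)
Product: 20 3β-angeloyloxy-8α-(tert-butyldimethylsilyloxy)eudesm-11-en-4β-ol
Conditions: 19, 2,4,6-trichlorobenzoyl chloride, Et3N, toluene, rt; then 18, 80 °C
Reagents that add atoms: angelic acid, C/C=C(/C)C(=O)O
Why: Yamaguchi esterification run without a nucleophilic catalyst, in which the mixed anhydride acylates only the secondary equatorial C3 hydroxyl (the tertiary C4 hydroxyl is inert) and the absence of DMAP avoids Z to E isomerisation to the tiglate.

Step 13
Reactants: 20 the hydroxy angelate; 21 acetic anhydride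
Product: 22 4β-acetoxy-3β-angeloyloxy-8α-(tert-butyldimethylsilyloxy)eudesm-11-ene
Conditions: Ac2O (10 equiv), DMAP (0.5 equiv), Et3N, toluene, 60 °C
Reagents that add atoms: acetic anhydride, CC(=O)OC(C)=O
Why: DMAP-catalysed acylation of a tertiary alcohol with a large excess of anhydride and gentle heating, on a substrate that offers no other nucleophilic site and in which migration of the angelate to the tertiary oxygen is thermodynamically uphill.

Step 14
Reactants: 22 the silylated diester
Product: 23 4β-acetoxy-3β-angeloyloxyeudesm-11-en-8α-ol
Conditions: HF·pyridine, pyridine, THF, 0 °C → rt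
Reagents that add atoms: none
Why: Fluoride-mediated desilylation in a weakly acidic medium should free the C8 hydroxyl without hydrolysing or migrating either ester and without touching the isopropenyl group.

Step 15
Reactants: 23 the C8 alcohol
Product: 24 4β-acetoxy-3β-angeloyloxy-7β-isopropenyl-eudesm-11-en-8-one
Conditions: Dess–Martin periodinane, CH2Cl2, 0 °C → rt
Reagents that add atoms: none
Why: Dess–Martin oxidation of the only free hydroxyl gives the β,γ-unsaturated C8 ketone under conditions that leave the esters and the angelate geometry intact.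

Step 16
Reactants: 24 the β,γ-unsaturated ketone
Product: 25 4β-acetoxy-3β-angeloyloxyeudesm-7(11)-en-8-one, (3S,4R,5R,10R), the target CNP0141494.2
Conditions: DBU (0.5 equiv), CH2Cl2, rt
Reagents that add atoms: none
Why: Base-catalysed β,γ to α,β isomerisation through the C7 dienolate (isopulegone to pulegone type) is driven by conjugation with the tetrasubstituted C7=C11 alkene, and the non-nucleophilic amidine should leave both esters alone, since no leaving group sits β to the dienolate carbons.

## Compound list

1 | 2-(3-methoxyphenyl)ethanol | COc1cccc(CCO)c1 | starting material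
2 | 2-(5-methoxycyclohexa-1,4-dien-1-yl)ethanol | COC1=CCC=C(CCO)C1 | intermediate
3 | 3-(2-hydroxyethyl)cyclohex-2-en-1-one | O=C1C=C(CCO)CCC1 | intermediate
4 | 3-[2-(tert-butyldimethylsilyloxy)ethyl]cyclohex-2-en-1-one | O=C1C=C(CCO[Si](C)(C)C(C)(C)C)CCC1 | intermediate
5 | trimethylaluminium | C[Al](C)C | starting material
6 | dimethylaluminium (R)-enolate (C4=C5) | C[Al](C)OC1=C[C@@](C)(CCO[Si](C)(C)C(C)(C)C)CCC1 | intermediate
7 | [(3R)-3-[2-(tert-butyldimethylsilyloxy)ethyl]-3-methylcyclohex-1-en-1-yl]oxytrimethylsilane | C[Si](C)(C)OC1=C[C@@](C)(CCO[Si](C)(C)C(C)(C)C)CCC1 | intermediate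
8 | prenyl bromide | CC(C)=CCBr | starting material
9 | lithium (R)-enolate (C4=C5) | [Li]OC1=C[C@@](C)(CCO[Si](C)(C)C(C)(C)C)CCC1 | intermediate
10 | (2R,3R)-3-[2-(tert-butyldimethylsilyloxy)ethyl]-3-methyl-2-(3-methylbut-2-en-1-yl)cyclohexan-1-one | O=C1CCC[C@](C)(CCO[Si](C)(C)C(C)(C)C)[C@H]1CC=C(C)C | intermediate
11 | (2R,3R)-3-(2-hydroxyethyl)-3-methyl-2-(3-methylbut-2-en-1-yl)cyclohexan-1-one | O=C1CCC[C@](C)(CCO)[C@H]1CC=C(C)C | intermediate
12 | 2-[(1R,2R)-1-methyl-2-(3-methylbut-2-en-1-yl)-3-oxocyclohexyl]acetaldehyde | O=CC[C@@]1(C)CCCC(=O)[C@@H]1CC=C(C)C | intermediate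
13 | 8α-hydroxy-7β-isopropenyl-10β-methyl-5αH-trans-decalin-4-one | O=C1CCC[C@]2(C)C[C@H](O)[C@@H](C(C)=C)C[C@H]21 | intermediate
14 | 8α-TBS ether of 13 | O=C1CCC[C@]2(C)C[C@H](O[Si](C)(C)C(C)(C)C)[C@@H](C(C)=C)C[C@H]21 | intermediate
15 | 3β-hydroxy-4,4-dimethoxy-8α-(TBSO)-7β-isopropenyl-10β-methyl-5αH-trans-decalin | O[C@H]1CC[C@]2(C)C[C@H](O[Si](C)(C)C(C)(C)C)[C@@H](C(C)=C)C[C@H]2C1(OC)OC | intermediate
16 | 3β-hydroxy-8α-(TBSO)-7β-isopropenyl-10β-methyl-5αH-trans-decalin-4-one | O[C@H]1CC[C@]2(C)C[C@H](O[Si](C)(C)C(C)(C)C)[C@@H](C(C)=C)C[C@H]2C1=O | intermediate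
17 | methylmagnesium bromide | C[Mg]Br | starting material
18 | 8α-(TBSO)eudesm-11-ene-3β,4β-diol | O[C@H]1CC[C@]2(C)C[C@H](O[Si](C)(C)C(C)(C)C)[C@@H](C(C)=C)C[C@H]2[C@@]1(C)O | intermediate
19 | angelic acid | C/C=C(/C)C(=O)O | starting material
20 | 3β-angeloyloxy-8α-(TBSO)eudesm-11-en-4β-ol | C/C=C(/C)C(=O)O[C@H]1CC[C@]2(C)C[C@H](O[Si](C)(C)C(C)(C)C)[C@@H](C(C)=C)C[C@H]2[C@@]1(C)O | intermediate
21 | acetic anhydride | CC(=O)OC(C)=O | starting material
22 | 4β-acetoxy-3β-angeloyloxy-8α-(TBSO)eudesm-11-ene | C/C=C(/C)C(=O)O[C@H]1CC[C@]2(C)C[C@H](O[Si](C)(C)C(C)(C)C)[C@@H](C(C)=C)C[C@H]2[C@@]1(C)OC(C)=O | intermediate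
23 | 4β-acetoxy-3β-angeloyloxyeudesm-11-en-8α-ol | C/C=C(/C)C(=O)O[C@H]1CC[C@]2(C)C[C@H](O)[C@@H](C(C)=C)C[C@H]2[C@@]1(C)OC(C)=O | intermediate
24 | 4β-acetoxy-3β-angeloyloxy-7β-isopropenyl-eudesm-11-en-8-one | C/C=C(/C)C(=O)O[C@H]1CC[C@]2(C)CC(=O)[C@@H](C(C)=C)C[C@H]2[C@@]1(C)OC(C)=O | intermediate
25 | 4β-acetoxy-3β-angeloyloxyeudesm-7(11)-en-8-one (CNP0141494.2) | C/C=C(/C)C(=O)O[C@H]1CC[C@]2(C)CC(=O)C(=C(C)C)C[C@H]2[C@@]1(C)OC(C)=O | target

Total step count: 16. Longest linear sequence: 16 (1 → 25).

## Steps most likely to fail

**Step 9 (C3 hydroxylation).** The α-iodanyl ketone may be diverted before the oxygen transfer. This could happen by Favorskii-type ring contraction through the C5 enolate or by slow methoxide addition to the hindered C4 carbonyl. Long exposure to KOH may also start to erode the silyl ether. The fallback replaces the built-in inversion by oxygenation on the easy face followed by a separate inversion.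
- It sets out from 14 and comes back at 16, leaving out 15 and step 10.
- KN(SiMe3)2 in THF at −78 °C forms the C3 enolate. 2-(Phenylsulfonyl)-3-phenyloxaziridine should oxygenate it on the axial, less hindered α face to give the 3α-hydroxy ketone F1.
- A Mitsunobu reaction (4-nitrobenzoic acid, PPh3, DIAD, toluene) inverts this axial carbinol, which is activated by the neighbouring carbonyl, to the 3β-(4-nitrobenzoyloxy) ketone F2.
- K2CO3 in MeOH then releases 16.

**Step 13 (tertiary acetate).** Acylation of the axial hydroxyl, which is syn-axial to the C10 methyl, may be too slow. Under forcing conditions the angeloyl group may migrate from O3 to O4, followed by fast acetylation of the freed secondary hydroxyl, or the carbinol may dehydrate. The fallback delivers the acetyl group intramolecularly instead of by bimolecular acylation, and reverses the order of the two esters.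
- It sets out from 18 and comes back at 22, leaving out 20.
- Trimethyl orthoacetate with catalytic PPTS in CH2Cl2 ties the cis diol into the cyclic orthoacetate F3.
- Short treatment with aqueous acetic acid opens it. The stereoelectronic preference of such ax/eq orthoesters for the axial ester should give the 4β-acetoxy-3β-ol F4.
- F4 is then angeloylated with the preformed mixed anhydride of step 12 at the lowest workable temperature to give 22.

**Step 7 (ene closure).** The trans relationship of the two arms may leak. This could come from carry-over of the minor alkylation epimer of step 4 or from enolisation toward C5 before or during the Lewis acid treatment. Part of the material would then close to a cis-fused decalone. The fallback replaces kinetic control of the ring fusion by thermodynamic control.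
- It sets out from 12 and comes back at 13.
- Material containing the C5-epimeric cis-arm keto aldehyde F5 is not separated but cyclised as a whole with Me2AlCl.
- F5 should close through the ring B chair that keeps the C10 methyl axial, giving the cis-fused 5βH hydroxy ketone F6.
- The crude product is then equilibrated with NaOMe in MeOH. This inverts C5 of F6 through the C4 enolate toward the more stable trans-fused isomer, which is 13.

## Further compounds

F1 | step 9 | 3α-hydroxy-8α-(TBSO)-7β-isopropenyl-10β-methyl-5αH-trans-decalin-4-one | O[C@@H]1CC[C@]2(C)C[C@H](O[Si](C)(C)C(C)(C)C)[C@@H](C(C)=C)C[C@H]2C1=O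
F2 | step 9 | 3β-(4-nitrobenzoyloxy)-8α-(TBSO)-7β-isopropenyl-10β-methyl-5αH-trans-decalin-4-one | O=C(O[C@H]1CC[C@]2(C)C[C@H](O[Si](C)(C)C(C)(C)C)[C@@H](C(C)=C)C[C@H]2C1=O)c1ccc([N+](=O)[O-])cc1
F3 | step 13 | 3β,4β-O-(1-methoxyethylidene) orthoacetate of 18 (orthoester carbon unassigned) | COC1(C)O[C@H]2CC[C@]3(C)C[C@H](O[Si](C)(C)C(C)(C)C)[C@@H](C(C)=C)C[C@H]3[C@@]2(C)O1
F4 | step 13 | 4β-acetoxy-8α-(TBSO)eudesm-11-en-3β-ol | O[C@H]1CC[C@]2(C)C[C@H](O[Si](C)(C)C(C)(C)C)[C@@H](C(C)=C)C[C@H]2[C@@]1(C)OC(C)=O
F5 | step 7 | 2-[(1R,2S)-1-methyl-2-(3-methylbut-2-en-1-yl)-3-oxocyclohexyl]acetaldehyde (arms cis) | O=CC[C@@]1(C)CCCC(=O)[C@H]1CC=C(C)C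
F6 | step 7 | 8α-hydroxy-7β-isopropenyl-10β-methyl-5βH-cis-decalin-4-one | O=C1CCC[C@]2(C)C[C@H](O)[C@@H](C(C)=C)C[C@@H]21
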